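The runs were computed with made-up constants, and the scatter is random.

I began from a one-step world, in which each incoming ligand turned one starting complex into one complex with one exchanged, so that the percentage made equalled the equivalents charged. I therefore took as my measure the capture: the fraction of the starting complex held as complex with one exchanged on the plateau, per equivalent of incoming ligand charged.

| setting | cedar | oak | flask |
|---|---|---|---|
| starting complex | 0.49 M | 0.49 M | 0.49 M |
| incoming ligand | 0.25 equiv | 0.38 equiv | 0.500 equiv |
| scavenger | 0.80 equiv | 0.80 equiv | 0.800 equiv |
| remark | run made earlier | run made earlier |  |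
| time |  |  | 12 h |

| run | time / h | complex with one exchanged / % | starting complex / % |
|---|---|---|---|
| cedar | 0.833 | 21 | 78 |
| cedar | 1.33 | 26 | 74 |
| cedar | 2.50 | 25 | 76 |
| cedar | 5.00 | 26 | 74 |
| cedar | 10.0 | 26 | 77 |
| oak | 0.833 | 33 | 66 |
| oak | 2.50 | 33 | 64 |
| oak | 4.00 | 32 | 64 |
| oak | 6.00 | 35 | 66 |
| oak | 10.0 | 36 | 61 |

(standard deviation of a reading: 1.5 percentage points)

1. equivalents of incoming ligand to starting complex, everything else as given, that leave most complex with one exchanged at 12 h
2. the amount of complex with one exchanged then, in percent of the starting complex charged
3. the amount of complex with one exchanged with the amounts as given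

- the earlier runs were read with a standard deviation of 1.5 percentage points

I went through the settings one after the other. By hand, more time does nothing once the ligand has reacted, and the readings agreed: cedar stood at 26 % by 1.33 h and at 26 % at 10.0 h, while oak moved from 33 % to 36 % against a scatter of 1.5 points. Starting concentration and scavenger were the same in both runs, so the readings could not test them, and I held them; the scavenger charge of 0.800 equiv stood above the 0.500 equiv of ligand in the flask.

That left the ligand. Cedar read a capture of 1.03. Oak, the nearer run to the flask, read 0.889, lower than cedar's reading, and this oak capture was the number I carried forward. Applying the capture of the nearest run, I reckoned 44.5 % for the flask. Two runs showed no peak, so I committed to no optimum.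

The forecast gave 44 % for the flask; for the best charge it gave 60 % at 0.85 equiv, on the ground that “scavenger probably caps total exchange”.

The flask gave 44.1 %, and the best charge was 0.695 equiv, giving 50.9 %.

    leaving ligand + incoming ligand ⇌ idle adduct, settled at all times (K = 0.790 L mol⁻¹)
    complex with one exchanged + incoming ligand → over-reaction product (k = 0.00610 L mol⁻¹ min⁻¹)
    scavenger + leaving ligand → scavenged by-product (k = 1.60 L mol⁻¹ min⁻¹)
    complex with one exchanged + incoming ligand ⇌ leaving ligand + complex with two exchanged (K = 1.10, k = 0.00800 L mol⁻¹ min⁻¹)
    starting complex + incoming ligand ⇌ leaving ligand + complex with one exchanged (K = 0.0700, k = 0.200 L mol⁻¹ min⁻¹)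

The flask's capture was 0.882, beside the 0.889 read from oak, and incoming ligand was the flask's limiting reagent, with 0 % of it left at 12.0 h against 53 % of the starting complex. The neighbouring flask charged 0.120 equiv of ligand, with the other charges and the time held. Its nearest run is cedar, so I multiplied the capture of 1.03 read from cedar by that charge and obtained 12.4 %. The neighbour gave 11.9 %, with 0 % of its ligand and 85 % of its scavenger left.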